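You cannot get J ahead of X at any time in these three flasks, because both start from zero, both are fed from Q.Z, and the step from Q.Z to X taken alone gives Q.Z a half-life of 0.889 h, but the step from Q.Z to J taken alone gives it 3.47 h.

the same everywhere: Q 0.50 M; time 4.0 h
- dawn: Z 1.20 equiv
- dusk: Z 0.910 equiv
- midnight: Z 0.700 equiv

    Q + J ⇌ Q.J, settled at all times (K1 = 5.8 M⁻¹)
    Q.Z → J (k2 = 0.20 h⁻¹)
    Q.Z → X (k3 = 0.78 h⁻¹)
    L ⇌ J, rate k4*(cs4 - [J]) while solid is left; crystals form when [J] > cs4 (cs4 = 0.28 M, k4 = 2.0 h⁻¹)
    Q + Z → Q.Z (k5 = 1.0 M⁻¹ h⁻¹)

1. which of these there is most of at the end, counted by the Q in it, dawn (Q / Q.Z / J / X)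
2. which of these there is most of at the end, counted by the Q in it, dusk (Q / Q.Z / J / X)
3. which of these there is most of at the end, counted by the Q in it, midnight (Q / Q.Z / J / X)
4. the largest of these amounts at the end, in percent of the Q charged, dawn
5. the largest of these amounts at the end, in percent of the Q charged, dusk
6. the largest of these amounts at the end, in percent of the Q charged, midnight

- percent here means Q units held: one Q.J counts as two
- what is said of J includes Q.J and L
- L is a solid; its amount is given per volume of the solution
- in an amount of J, one Q.J counts as one J
- run time (dawn): 4.0 h

Those two half-lives are the pair to hold on to. Their ratio, X made per J made, is the branching ratio 3.90, a selectivity factor, and it gives X a share of 79.6% of every Q.Z that leaves. Step 1 and step 4 only move J between its forms, and J is counted with Q.J and L, so they leave this ratio as it is. Step 4 should not even begin: if the whole charge of Q went through Q.Z, J would come to 0.102 M, less than the solubility 0.28 M.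

So the contest is between X and Q. Q.Z drains with a half-life of 0.707 h, shorter than the run of 4.0 h, so I treat it as a small correction and set it aside. Then X is the share 79.6% of what step 5 has converted. Step 5 as an ordinary second-order reaction, with Q.J ignored, leaves Q at 25.3% at dawn, 37.5% at dusk and 48.7% at midnight. My X is then 59.5%, 49.7% and 40.8%, so I commit to X leading at dawn and dusk and Q leading at midnight. The forecast names the same leaders, X, X and Q, but with different figures, 50%, 42% and 51%, and says “unreacted free Q stays the largest at midnight”.

The simulation gives X at 50.5% at dawn, X at 42.1% at dusk and Q at 44.6% at midnight. At dawn Q.Z still holds 8.99% at the end, the amount my reckoning set aside. J at dawn stands at 13.0%, all forms counted, so X over J reads 3.90. Take the dawn flask with 0.480 equiv of Z instead: Q leads there at 59.0%, X reaches 25.3%, the branching ratio 3.90 turns that into 6.49% of J, and J stands at 6.48%.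

Its constants are invented; the run is a simulation.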